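Ring numbering used throughout: ring A is C1 (OMe), C2 (Br), C3 (Me), C4 (Cl), C5 (OH), C6 (ketone); ring B is C1 (ketone), C2 (CHO), C3 (OH), C4 (H), C5 (OH), C6 (prenyl). Compounds 1–15 are those of the steps and the compound list.

## The problem

Pestalone H (15) is a benzophenone whose carbonyl carbon sits between two aryl carbons that are both di-ortho-substituted: ring A C6, flanked by C1–OMe and C5–OH, and ring B C1, flanked by C2–CHO and C6–prenyl. There is no stereocentre, and the only alkene carries two identical methyl groups, so nothing in the molecule can or must control configuration. The difficulties are regiochemistry and steric congestion.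

Ring A is hexasubstituted and unsymmetrical in two linked ways. One oxygen is methylated and the other is free, and bromine lies next to the methyl ether while chlorine lies next to the phenol. A symmetrical orcinol precursor with late mono-demethylation therefore cannot be used, and the two oxygens must differ from the first step. Ring B carries an aldehyde directly beside the ketone, two phenols and a C-prenyl group that must sit on one specific carbon of a phloroglucinol core.

Several groups limit the methods that can be used:
- The 2-aroylbenzaldehyde unit collapses to a phthalide by hydride shift when hydroxide, alkoxide or amines add to the aldehyde.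
- The aldehyde rules out aryllithium or Grignard chemistry on ring B.
- The prenyl alkene beside a phenol closes to a chroman in strong acid and does not survive hydrogenation.
- The aryl bromide and chloride exclude reductive deprotections.

The enabling feature is that the ketone is a single carbon between two aryl carbons, so it can be supplied as carbon monoxide (13). Ring A C6 can carry iodine, the weakest of its three carbon–halogen bonds and the position that electrophilic halogenation reaches last. Ring B C1 can carry boron, which derives from the third oxygen of phloroglucinaldehyde and tolerates the neighbouring formyl group. Both carbonyl groups then appear directly at their final oxidation level.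

## Retrosynthesis

**15 from 14.** The three phenolic O–CH2 bonds of the methoxymethyl ethers in 14 are cut. Other protecting groups are less suitable:
- Methyl ethers could not be told apart from the ring A methoxy group.
- Benzyl ethers would need hydrogenolysis, which destroys the prenyl group and the C–Br bond.
- Silyl ethers put bulk beside both reacting carbons and are labile to carbonate.

The methoxymethyl group is small, inert to base and palladium, and leaves in dilute acid. The skeleton is unchanged, but three acidic phenols that would quench base and chelate palladium are masked. The forward step must use acid mild enough to leave the prenylphenol open.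

**14 from 5, 12 and 13.** Both bonds to the ketone carbon are cut: ring A C6–CO and CO–ring B C1. Cutting only one of them (aryl-metal plus aldehyde, or aryl-metal plus acyl donor) would require a masked second formyl group on ring B and a late oxidation next to it, and would bring an organolithium near an aldehyde. The two-bond cut gives the aryl iodide 5, the arylboronate 12 and carbon monoxide 13. These are two benzene derivatives of similar size, each made independently, and a gas. The forward reaction has to meet three demands:
- oxidative addition at C–I only;
- capture of 13 before the aryl transfer;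
- transmetalation of a doubly ortho-substituted boronate onto a hindered aroylpalladium.

**5 from 1 through 4, 3 and 2.** The ring A O–CH2 bond (5 to 4) and then the C–I, C–Cl and C–Br bonds are cut in that order (4 to 3 to 2 to 1). Each halogen is placed by the directing groups present at that stage:
- bromine goes para to the free hydroxyl of 1;
- chlorine goes ortho to the hydroxyl and para to the methoxy group of 2;
- iodine goes to the last free position of 3, between the two oxygens, which is exactly the carbon that must react in the key step.

Starting from the mono-methyl ether 1 keeps the two oxygens different throughout. The sequence depends on para-selective bromination in the first step.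

**12 from 9 through 10.** The C–B bond of 12 is cut to the aryl triflate 10 and bis(pinacolato)diboron 11, and the S–O bond of 10 is cut to the phenol 9. Halogen–metal exchange is excluded by the aldehyde, and C–H borylation is excluded because C1 is flanked on both sides. A palladium-catalysed borylation of a triflate tolerates the formyl group. The forward reaction must borylate a di-ortho-substituted triflate.

**9 from 6 and 7 through 8.** Two O–CH2 bonds (9 to 8) and the C–C bond to the prenyl group (8 to 6 plus prenyl bromide 7) are cut. In the symmetrical aldehyde 6 the two free ring positions are equivalent, so the prenyl group can only enter at the right carbon. After that the three hydroxyls differ: one is para to the aldehyde, one is ortho and next to hydrogen, and one is ortho and wedged between aldehyde and prenyl. The last is the one that must stay free for triflation. The forward steps need C- over O-alkylation and a selective double protection.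

## Roads not taken

**Alternative 1:** Ring B would be built last by cutting C1–C6 and C2–C3. The partners are the ring A propargylic acetate A1 (methyl 4-acetoxy-4-[3-bromo-5-chloro-2-methoxy-6-(methoxymethoxy)-4-methylphenyl]but-2-ynoate, racemic) and the bis-silyl dienol ether A2 ((3Z)-1-methoxy-7-methyl-1,3-bis(trimethylsilyloxy)octa-1,3,6-triene). On heating, the nucleophilic C4 terminus of A2 should attack the alkyne carbon β to the ester. The Diels–Alder adduct should aromatise by elimination, and mild acid should leave the resorcinol A3 (methyl 2-{acetoxy[3-bromo-5-chloro-2-methoxy-6-(methoxymethoxy)-4-methylphenyl]methyl}-4,6-dihydroxy-3-(3-methylbut-2-enyl)benzoate, racemic).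
- Merits: every ring B substituent is placed by the cycloaddition. No phloroglucinol has to be protected selectively, no C- versus O-prenylation arises, and no hindered palladium coupling is needed. In ring B regiocontrol this road is better than the chosen one.
- What the chosen plan sets against it: the symmetry of 6, which fixes the prenylation site, and a Claisen-based detour held in reserve.
- Weak points: the alkyne is internal and carries a bulky, fully substituted aryl carbinol. The diene bears a substituent on its reacting terminus, which slows the cycloaddition and makes the diene geometry matter. The propargylic acetate can ionise at the temperature needed.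
- Oxidation levels: A3 is wrong at both carbons. The ester must become the aldehyde and the acetoxy carbinol the ketone. Once the acetate is removed the carbinol lactonises onto the ester, so the way back is reduction to a diol and double oxidation, with over-oxidation to the lactone as the standing danger.
- Comparison: at least five steps would follow the key step, against one in the chosen plan, and a stereocentre would be made only to be destroyed.

**Alternative 2:** Ring A would be built last by cutting C5–C6 and C1–C2. The partners are the cyclobutenone A4 (2-bromo-4-chloro-3-methylcyclobut-2-enone) and the ring B alkynyl ether A5 (tert-butyl({1-[2-(dimethoxymethyl)-3,5-bis(methoxymethoxy)-6-(3-methylbut-2-enyl)phenyl]-3-methoxyprop-2-yn-1-yl}oxy)dimethylsilane, racemic). Heating in toluene should bring about four-electron ring opening, [2+2] cycloaddition, a second ring opening and six-electron electrocyclisation. The product would be the phenol A6, the tert-butyldimethylsilyl ether of (3-bromo-5-chloro-6-hydroxy-2-methoxy-4-methylphenyl)[2-(dimethoxymethyl)-3,5-bis(methoxymethoxy)-6-(3-methylbut-2-enyl)phenyl]methanol (racemic).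
- Merits: the whole substitution pattern of ring A, including methoxy versus hydroxy and bromine versus chlorine, is written into the two partners and cannot go wrong. Here this road is clearly better than the chosen one, which relies on directing effects in steps 1 and 2.
- What the chosen plan sets against it: a four-step sequence from a commercial phenol whose last halogenation is unambiguous, and a reordered halogenation held in reserve.
- Weak points: A4 is a small, doubly halogenated cyclobutenone that is not commercial and whose own preparation is uncertain. Its C4 chloride may be lost at the ketene stage. A5 needs a ring B carbon already attached at C1, so a hindered ring B triflate such as 10 would have to be carbonylated anyway.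
- Comparison: A6 is a carbinol, so desilylation, oxidation and hydrolysis follow (three steps). The chosen plan is shorter and uses a known catalyst class and commercial materials.

**Alternative 3:** Ring B would be folded from a chain by cutting C6–C1 and C1–C2. The trianion of the diketo ester A7 (methyl 9-methyl-3,5-dioxodec-8-enoate) would be acylated at its terminal carbanion by the ester carbonyl of the ring A aroylformate A8 (methyl 2-[3-bromo-5-chloro-2-methoxy-6-(methoxymethoxy)-4-methylphenyl]-2-oxoacetate). The tetracarbonyl chain would then close by aldol condensation and aromatise to A9 (methyl 2-[3-bromo-5-chloro-2-methoxy-6-(methoxymethoxy)-4-methylbenzoyl]-4,6-dihydroxy-3-(3-methylbut-2-enyl)benzoate).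
- Merits: the diaryl ketone arrives at the right oxidation level, no transition metal is needed, and the congested bond is closed intramolecularly. In coping with the tetra-ortho environment this road may be better than an intermolecular coupling. A8 is also only one or two operations from 5.
- What the chosen plan sets against it: the precedent of bulky carbene–palladium catalysts for hindered diaryl ketones, and an acyl coupling held in reserve.
- Weak points: the carbanion to be acylated is secondary, and proton transfer competes. A8 offers two electrophilic carbonyls. The acylated chain has other ways to close, through the aroyl ketone or through oxygen.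
- Oxidation level: A9 is an ester. A chelated, hindered salicylate cannot be reduced to the aldehyde beside a diaryl ketone, so both would be reduced and re-oxidised, with the same lactone danger as in Alternative 1.
- Comparison: four or more steps follow the key step, and A7 needs its own preparation.

Key step: step 9

Remark on the chemistry: pestalone H has no stereocentre and no stereogenic double bond, so no configuration needs to be specified for any compound of the route.

## Route

Step 1
Reactants: 1 3-methoxy-5-methylphenol
Product: 2 4-bromo-3-methoxy-5-methylphenol
Conditions: NBS (1.0 equiv), MeCN, −20 °C to 0 °C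
Reagents that add atoms: N-bromosuccinimide, O=C1CCC(=O)N1Br
Why: Electrophilic aromatic bromination; the free hydroxyl is the strongest donor and should direct the single equivalent of bromine to its para position (ring A C2), which is also ortho to the methoxy group. Low temperature and a polar solvent are chosen to favour para attack and to stop at monobromination.

Step 2
Reactants: 2 4-bromo-3-methoxy-5-methylphenol
Product: 3 4-bromo-2-chloro-5-methoxy-3-methylphenol
Conditions: SO2Cl2 (1.05 equiv), CH2Cl2, 0 °C
Reagents that add atoms: sulfuryl chloride, O=S(=O)(Cl)Cl
Why: Electrophilic aromatic chlorination at ring A C4, which is ortho to the hydroxyl and para to the methoxy group. The only other free position (C6) lies between the two oxygens, the slowest site of a resorcinol ether towards halogenation.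

Step 3
Reactants: 3 4-bromo-2-chloro-5-methoxy-3-methylphenol
Product: 4 4-bromo-2-chloro-6-iodo-5-methoxy-3-methylphenol
Conditions: NIS (1.1 equiv), TsOH·H2O (0.1 equiv), MeCN, rt
Reagents that add atoms: N-iodosuccinimide, O=C1CCC(=O)N1I
Why: Acid-activated electrophilic iodination of a phenol; ring A C6 is the only ring position left and is ortho to both oxygen donors, so no regiochemical choice remains.

Step 4
Reactants: 4 4-bromo-2-chloro-6-iodo-5-methoxy-3-methylphenol
Product: 5 1-bromo-3-chloro-5-iodo-6-methoxy-4-(methoxymethoxy)-2-methylbenzene
Conditions: MOMCl, i-Pr2NEt, CH2Cl2, 0 °C to rt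
Reagents that add atoms: chloromethyl methyl ether, COCCl
Why: O-Alkylation (Williamson-type) of an acidic di-ortho-halophenol with a small, highly reactive electrophile; the methoxymethyl ether adds little bulk beside the iodide and is stable to base and palladium.

Step 5
Reactants: 6 2,4,6-trihydroxybenzaldehyde; 7 prenyl bromide (1-bromo-3-methylbut-2-ene)
Product: 8 2,4,6-trihydroxy-3-(3-methylbut-2-enyl)benzaldehyde
Conditions: DBU (1.0 equiv), THF, 0 °C to rt
Reagents that add atoms: none
Why: C-Alkylation of the ambident phloroglucinaldehyde anion by a soft allylic bromide; the two free ring positions of 6 are equivalent, so mono-C-prenylation can give only one regioisomer. Prenyl bromide is kept limiting to restrain double prenylation.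

Step 6
Reactants: 8 2,4,6-trihydroxy-3-(3-methylbut-2-enyl)benzaldehyde
Product: 9 2-hydroxy-4,6-bis(methoxymethoxy)-3-(3-methylbut-2-enyl)benzaldehyde
Conditions: MOMCl (2.1 equiv), i-Pr2NEt (2.5 equiv), CH2Cl2, 0 °C
Reagents that add atoms: chloromethyl methyl ether, COCCl
Why: Selective O-alkylation; the hydroxyl para to the aldehyde is the most acidic and least hindered and should react first, followed by the ortho hydroxyl next to ring hydrogen. The hydroxyl wedged between aldehyde and prenyl group stays free, held by the hydrogen bond to the carbonyl oxygen.

Step 7
Reactants: 9 2-hydroxy-4,6-bis(methoxymethoxy)-3-(3-methylbut-2-enyl)benzaldehyde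
Product: 10 2-formyl-3,5-bis(methoxymethoxy)-6-(3-methylbut-2-enyl)phenyl trifluoromethanesulfonate
Conditions: Tf2O, pyridine, CH2Cl2, −20 °C to 0 °C
Reagents that add atoms: trifluoromethanesulfonic anhydride, O=S(=O)(OS(=O)(=O)C(F)(F)F)C(F)(F)F
Why: O-Sulfonylation of a salicylaldehyde-type phenol; the anhydride is reactive enough for a chelated, flanked hydroxyl, and excess pyridine keeps the medium free of triflic acid so that the acetals and the alkene are not touched.

Step 8
Reactants: 10 2-formyl-3,5-bis(methoxymethoxy)-6-(3-methylbut-2-enyl)phenyl trifluoromethanesulfonate; 11 bis(pinacolato)diboron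
Product: 12 4,6-bis(methoxymethoxy)-3-(3-methylbut-2-enyl)-2-(4,4,5,5-tetramethyl-1,3,2-dioxaborolan-2-yl)benzaldehyde
Conditions: Pd2(dba)3 (dba = dibenzylideneacetone), XPhos (2-dicyclohexylphosphino-2′,4′,6′-triisopropylbiphenyl), KOAc, 1,4-dioxane, 100 °C
Reagents that add atoms: none
Why: Miyaura borylation: oxidative addition of the aryl triflate to zerovalent palladium, acetate-assisted transmetalation from 11 and reductive elimination. The bulky biaryl phosphine is chosen for the di-ortho-substituted triflate, and the weak acetate base leaves the aldehyde alone and suppresses biaryl formation.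

Step 9
Reactants: 5 1-bromo-3-chloro-5-iodo-6-methoxy-4-(methoxymethoxy)-2-methylbenzene; 12 4,6-bis(methoxymethoxy)-3-(3-methylbut-2-enyl)-2-(4,4,5,5-tetramethyl-1,3,2-dioxaborolan-2-yl)benzaldehyde; 13 carbon monoxide
Product: 14 2-[3-bromo-5-chloro-2-methoxy-6-(methoxymethoxy)-4-methylbenzoyl]-4,6-bis(methoxymethoxy)-3-(3-methylbut-2-enyl)benzaldehyde
Conditions: 5 (1.2 equiv), [PdCl2(IPr)(3-chloropyridine)] (5 mol %; IPr = 1,3-bis(2,6-diisopropylphenyl)imidazol-2-ylidene), Cs2CO3 (3 equiv), CO (4 bar), chlorobenzene, 80 °C
Reagents that add atoms: none
Why: The precatalyst is reduced in the flask to a carbene-ligated zerovalent palladium species that inserts into the C6–I bond of 5, and 13 then inserts into the aryl–palladium bond to give an aroyl divalent palladium iodide whose reacting carbon stands one atom away from the crowded ring. Cs2CO3 turns 12 into a borate that passes the ring B aryl group to palladium, and reductive elimination releases 14 and returns zerovalent palladium. The closest known reaction type is the carbonylative Suzuki–Miyaura coupling of di-ortho-substituted aryl iodides with arylboron reagents under [PdCl2(NHC)(3-chloropyridine)] catalysis to give hindered diaryl ketones; a tetra-ortho-substituted ketone lies at the edge of that scope. No ring is closed and no stereocentre is formed. The first selectivity needed is C–I over C–Br and C–Cl, secured by bond strength, by the lower electron density of palladium under carbon monoxide at 80 °C, and by keeping 12 as the limiting partner so that no nucleophile is left for the bromide. The second is insertion of 13 before aryl transfer, secured because direct coupling would have to build a tetra-ortho-substituted biaryl, which is slow, while the pressure of 13 makes acyl formation fast. The aldehyde of 12 is inert to these species. Anhydrous carbonate in a non-polar solvent keeps hydroxide away from the 2-aroylbenzaldehyde product, which would otherwise rearrange by hydride shift.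

Step 10
Reactants: 14 2-[3-bromo-5-chloro-2-methoxy-6-(methoxymethoxy)-4-methylbenzoyl]-4,6-bis(methoxymethoxy)-3-(3-methylbut-2-enyl)benzaldehyde
Product: 15 pestalone H, 2-(3-bromo-5-chloro-6-hydroxy-2-methoxy-4-methylbenzoyl)-4,6-dihydroxy-3-(3-methylbut-2-enyl)benzaldehyde
Conditions: HCl (3 M aq.), MeOH, 40 °C
Reagents that add atoms: none
Why: Acid-catalysed cleavage (transacetalisation to methanol) of three aryl methoxymethyl ethers; dilute acid at moderate temperature is the usual way to unmask ortho-prenylphenols without closing the chroman. Any dimethyl acetal formed at the aldehyde should revert on aqueous work-up, which is kept free of base to protect the 2-aroylbenzaldehyde unit.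

## Compound list

1 | 3-methoxy-5-methylphenol | COc1cc(C)cc(O)c1 | starting material
2 | 4-bromo-3-methoxy-5-methylphenol | COc1cc(O)cc(C)c1Br | intermediate
3 | 4-bromo-2-chloro-5-methoxy-3-methylphenol | COc1cc(O)c(Cl)c(C)c1Br | intermediate
4 | 4-bromo-2-chloro-6-iodo-5-methoxy-3-methylphenol | COc1c(I)c(O)c(Cl)c(C)c1Br | intermediate
5 | 1-bromo-3-chloro-5-iodo-6-methoxy-4-(methoxymethoxy)-2-methylbenzene | COCOc1c(I)c(OC)c(Br)c(C)c1Cl | intermediate
6 | 2,4,6-trihydroxybenzaldehyde | O=Cc1c(O)cc(O)cc1O | starting material
7 | prenyl bromide (1-bromo-3-methylbut-2-ene) | CC(C)=CCBr | starting material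
8 | 2,4,6-trihydroxy-3-(3-methylbut-2-enyl)benzaldehyde | O=Cc1c(O)cc(O)c(CC=C(C)C)c1O | intermediate
9 | 2-hydroxy-4,6-bis(methoxymethoxy)-3-(3-methylbut-2-enyl)benzaldehyde | O=Cc1c(OCOC)cc(OCOC)c(CC=C(C)C)c1O | intermediate
10 | 2-formyl-3,5-bis(methoxymethoxy)-6-(3-methylbut-2-enyl)phenyl trifluoromethanesulfonate | O=Cc1c(OCOC)cc(OCOC)c(CC=C(C)C)c1OS(=O)(=O)C(F)(F)F | intermediate
11 | bis(pinacolato)diboron | CC1(C)OB(OC1(C)C)B1OC(C)(C)C(C)(C)O1 | starting material
12 | 4,6-bis(methoxymethoxy)-3-(3-methylbut-2-enyl)-2-(4,4,5,5-tetramethyl-1,3,2-dioxaborolan-2-yl)benzaldehyde | O=Cc1c(OCOC)cc(OCOC)c(CC=C(C)C)c1B1OC(C)(C)C(C)(C)O1 | intermediate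
13 | carbon monoxide | [C-]#[O+] | starting material
14 | 2-[3-bromo-5-chloro-2-methoxy-6-(methoxymethoxy)-4-methylbenzoyl]-4,6-bis(methoxymethoxy)-3-(3-methylbut-2-enyl)benzaldehyde | O=Cc1c(OCOC)cc(OCOC)c(CC=C(C)C)c1C(=O)c1c(OCOC)c(Cl)c(C)c(Br)c1OC | intermediate
15 | pestalone H, 2-(3-bromo-5-chloro-6-hydroxy-2-methoxy-4-methylbenzoyl)-4,6-dihydroxy-3-(3-methylbut-2-enyl)benzaldehyde | COc1c(Br)c(C)c(Cl)c(O)c1C(=O)c1c(C=O)c(O)cc(O)c1CC=C(C)C | target

## Step count and least certain steps

Total step count: 10. Longest linear sequence: 6 steps (steps 1–4, 9, 10 or steps 5–8, 9, 10).

**Step 9 (key step).** The most likely failure is a stalled aryl transfer from the doubly ortho-substituted pinacol boronate to the hindered aroylpalladium intermediate. The acyl species would then be diverted to the carboxylate, or 12 would be lost by protodeboronation. A lesser danger is base-induced rearrangement of the 2-aroylbenzaldehyde product on prolonged heating.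

The fallback removes carbon monoxide from the palladium step and makes the ring A–carbonyl bond by classical carboxylation. It sets out from 5. Iodine–magnesium exchange with i-PrMgCl·LiCl in THF at −40 °C (the C–Br and C–Cl bonds should not exchange at this temperature) and quenching with carbon dioxide should give 3-bromo-5-chloro-2-methoxy-6-(methoxymethoxy)-4-methylbenzoic acid F1. Under neutral conditions, 1-chloro-N,N,2-trimethylprop-1-en-1-amine in CH2Cl2 should convert F1 into 3-bromo-5-chloro-2-methoxy-6-(methoxymethoxy)-4-methylbenzoyl chloride F2 without liberating acid that could open the neighbouring acetal. A two-component acyl Suzuki–Miyaura coupling of F2 with 12 (Pd(PPh3)4, Cs2CO3, toluene, 90 °C) then comes back to the route at 14. In this variant the aroylpalladium species forms directly and no carbon monoxide competes for coordination sites during the aryl transfer.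

**Step 1.** The most likely failure is attack para to the methoxy group (ring A C4) in competition with attack para to the hydroxyl (C2), together with some dibromination. The resulting regioisomers would be carried into the wrong bromo/chloro pattern.

The fallback reverses the order of the halogens and switches the controlling donor. It sets out from 1. Acetylation (Ac2O, pyridine) should give 3-methoxy-5-methylphenyl acetate F3, in which the methoxy group is the only strong donor. Chlorination with SO2Cl2 in CH2Cl2 should then go para to the methoxy group to give 2-chloro-5-methoxy-3-methylphenyl acetate F4. Methanolysis (K2CO3, MeOH) should give 2-chloro-5-methoxy-3-methylphenol F5. Bromination of F5 with NBS para to the hydroxyl, where the only other free site lies between the two oxygens, comes back to the route at 3.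

**Step 5 (with its consequence for step 6).** The most likely failure is O-alkylation and double C-alkylation of the phloroglucinol anion, which would make 8 a minor product. In step 6, protection of the wrong ortho hydroxyl would then give the isomeric phenol.

The fallback avoids both by protecting first and delivering the prenyl group intramolecularly. It sets out from 6. Double methoxymethylation (MOMCl, i-Pr2NEt, CH2Cl2) of the symmetrical aldehyde can only give 2-hydroxy-4,6-bis(methoxymethoxy)benzaldehyde F6. Palladium-catalysed O-allylation (Tsuji–Trost type) with tert-butyl 2-methylbut-3-en-2-yl carbonate (Pd(PPh3)4, THF, 0 °C) should give the tertiary ether 4,6-bis(methoxymethoxy)-2-[(2-methylbut-3-en-2-yl)oxy]benzaldehyde F7. On heating (toluene, 110 °C, or Eu(fod)3 in CHCl3 at 60 °C), aromatic Claisen rearrangement of F7 can only reach the one free ortho carbon. It comes back to the route at 9.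

**Step 10.** The most likely failure is acid-catalysed addition of the ring B C5 hydroxyl across the prenyl alkene (chroman formation). The hindered ring A ether may also be cleaved incompletely if the acid is kept mild enough to avoid that.

The fallback removes the protecting groups without a Brønsted acid. It sets out from 14. TMSOTf with 2,2′-bipyridyl in CH2Cl2 at 0 °C should transfer the three methoxymethyl groups to the bipyridyl nitrogen and leave 2-{3-bromo-5-chloro-2-methoxy-4-methyl-6-[(trimethylsilyl)oxy]benzoyl}-3-(3-methylbut-2-enyl)-4,6-bis[(trimethylsilyl)oxy]benzaldehyde F8. Its aryl silyl ethers should hydrolyse on addition of water at neutral pH, which comes back to the route at 15.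

## Further compounds

F1 | step 9 | 3-bromo-5-chloro-2-methoxy-6-(methoxymethoxy)-4-methylbenzoic acid | OC(=O)c1c(OCOC)c(Cl)c(C)c(Br)c1OC
F2 | step 9 | 3-bromo-5-chloro-2-methoxy-6-(methoxymethoxy)-4-methylbenzoyl chloride | O=C(Cl)c1c(OCOC)c(Cl)c(C)c(Br)c1OC
F3 | step 1 | 3-methoxy-5-methylphenyl acetate | COc1cc(C)cc(OC(C)=O)c1
F4 | step 1 | 2-chloro-5-methoxy-3-methylphenyl acetate | COc1cc(OC(C)=O)c(Cl)c(C)c1
F5 | step 1 | 2-chloro-5-methoxy-3-methylphenol | COc1cc(O)c(Cl)c(C)c1
F6 | step 5 | 2-hydroxy-4,6-bis(methoxymethoxy)benzaldehyde | O=Cc1c(O)cc(OCOC)cc1OCOC
F7 | step 5 | 4,6-bis(methoxymethoxy)-2-[(2-methylbut-3-en-2-yl)oxy]benzaldehyde | O=Cc1c(OC(C)(C)C=C)cc(OCOC)cc1OCOC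
F8 | step 10 | 2-{3-bromo-5-chloro-2-methoxy-4-methyl-6-[(trimethylsilyl)oxy]benzoyl}-3-(3-methylbut-2-enyl)-4,6-bis[(trimethylsilyl)oxy]benzaldehyde | COc1c(Br)c(C)c(Cl)c(O[Si](C)(C)C)c1C(=O)c1c(C=O)c(O[Si](C)(C)C)cc(O[Si](C)(C)C)c1CC=C(C)C
A1 | alternative 1 | methyl 4-acetoxy-4-[3-bromo-5-chloro-2-methoxy-6-(methoxymethoxy)-4-methylphenyl]but-2-ynoate (racemic) | COC(=O)C#CC(OC(C)=O)c1c(OC)c(Br)c(C)c(Cl)c1OCOC
A2 | alternative 1 | (3Z)-1-methoxy-7-methyl-1,3-bis(trimethylsilyloxy)octa-1,3,6-triene | COC(O[Si](C)(C)C)=C/C(O[Si](C)(C)C)=C/CC=C(C)C
A3 | alternative 1 | methyl 2-{acetoxy[3-bromo-5-chloro-2-methoxy-6-(methoxymethoxy)-4-methylphenyl]methyl}-4,6-dihydroxy-3-(3-methylbut-2-enyl)benzoate (racemic) | COC(=O)c1c(O)cc(O)c(CC=C(C)C)c1C(OC(C)=O)c1c(OC)c(Br)c(C)c(Cl)c1OCOC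
A4 | alternative 2 | 2-bromo-4-chloro-3-methylcyclobut-2-enone (racemic) | O=C1C(Br)=C(C)C1Cl
A5 | alternative 2 | tert-butyl({1-[2-(dimethoxymethyl)-3,5-bis(methoxymethoxy)-6-(3-methylbut-2-enyl)phenyl]-3-methoxyprop-2-yn-1-yl}oxy)dimethylsilane (racemic) | COC#CC(O[Si](C)(C)C(C)(C)C)c1c(C(OC)OC)c(OCOC)cc(OCOC)c1CC=C(C)C
A6 | alternative 2 | tert-butyldimethylsilyl ether of (3-bromo-5-chloro-6-hydroxy-2-methoxy-4-methylphenyl)[2-(dimethoxymethyl)-3,5-bis(methoxymethoxy)-6-(3-methylbut-2-enyl)phenyl]methanol (racemic) | COc1c(Br)c(C)c(Cl)c(O)c1C(O[Si](C)(C)C(C)(C)C)c1c(C(OC)OC)c(OCOC)cc(OCOC)c1CC=C(C)C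
A7 | alternative 3 | methyl 9-methyl-3,5-dioxodec-8-enoate | COC(=O)CC(=O)CC(=O)CCC=C(C)C
A8 | alternative 3 | methyl 2-[3-bromo-5-chloro-2-methoxy-6-(methoxymethoxy)-4-methylphenyl]-2-oxoacetate | COC(=O)C(=O)c1c(OC)c(Br)c(C)c(Cl)c1OCOC
A9 | alternative 3 | methyl 2-[3-bromo-5-chloro-2-methoxy-6-(methoxymethoxy)-4-methylbenzoyl]-4,6-dihydroxy-3-(3-methylbut-2-enyl)benzoate | COC(=O)c1c(O)cc(O)c(CC=C(C)C)c1C(=O)c1c(OC)c(Br)c(C)c(Cl)c1OCOC
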